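## Retrosynthetic overview

1. Prokinawan ⇐ mild acidic removal of four MOM ethers from the (2S)-flavanone; ring C is the last ring formed.
2. Ring C ⇐ enantioselective arylative one-carbon ring expansion: a cyclopropa[b]benzofuran-6b-ol (ring A + fused furanone + CH2) opens at the ring-fusion C–C bond to a 4-oxochroman-2-yl radical, which chiral nickel arylates with a catechol-derived aryl bromide (ring B).
3. Cyclopropanol ⇐ Simmons–Smith on a 3-silyloxybenzofuran ⇐ dihydrobenzofuranol from a salicylaldehyde and a sulfoxonium ylide (five-membered O-ring first, cyclopropane second, pyranone third).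
4. Ring A ⇐ resorcinol: bis-MOM ether, C2 lithiation/allylation, meta C–H borylation/oxidation to a symmetric phenol, ortho-formylation (symmetry fixes the later 6-substitution).
5. Side chain ⇐ hept-6-yn-2-one: MeMgBr, Negishi carboalumination/CH2O, Corey–Kim bromide.

Assumption: hept-6-yn-2-one is taken as a catalogue chemical, and the bis(oxazoline) antipode in step 13 is the one that delivers (2S), to be fixed by one model coupling.

Abbreviations: R = (E)-7-hydroxy-3,7-dimethyloct-2-en-1-yl, –CH2CH=C(CH3)CH2CH2CH2C(CH3)2OH; MOM = CH2OCH3.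

## Route

Step 1
Reactants: 1 hept-6-yn-2-one
Product: 2 2-methylhept-6-yn-2-ol
Conditions: MeMgBr (1.3 equiv), THF, −20 → 0 °C; aq. NH4Cl
Reagents that add atoms: methylmagnesium bromide, C[Mg]Br
Why: Grignard 1,2-addition to the methyl ketone outruns deprotonation of the terminal alkyne at low temperature and gives the tertiary carbinol of the side-chain terminus.

Step 2
Reactants: 2 2-methylhept-6-yn-2-ol
Product: 4 (E)-3,7-dimethyloct-2-ene-1,7-diol, via alkenylalane 3 (not isolated)
Conditions: AlMe3 (3 equiv), Cp2ZrCl2 (25 mol %), CH2Cl2, 0 → 23 °C; then n-BuLi, THF, −78 °C; (CH2O)n, −78 → 23 °C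
Reagents that add atoms: trimethylaluminium, C[Al](C)C; paraformaldehyde (formaldehyde unit), C=O
Why: Negishi zirconium-catalysed carboalumination adds CH3 and Al syn across the alkyne with Al at the terminus (the aluminium alkoxide of the OH is tolerated), and hydroxymethylation of the derived alanate proceeds with retention, which sets the E trisubstituted alkene.

Step 3
Reactants: 4 (E)-3,7-dimethyloct-2-ene-1,7-diol
Product: 5 (E)-8-bromo-2,6-dimethyloct-6-en-2-ol
Conditions: NBS, Me2S, CH2Cl2, −20 → 0 °C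
Reagents that add atoms: N-bromosuccinimide, O=C1CCC(=O)N1Br
Why: Corey–Kim halogenation activates only the primary allylic alcohol as an alkoxysulfonium ion, and bromide displaces it by SN2 without allylic shift or loss of E geometry, the tertiary alcohol being inert.

Step 4
Reactants: 6 resorcinol
Product: 7 1,3-bis(methoxymethoxy)benzene
Conditions: NaH, MOMCl, DMF, 0 → 23 °C
Reagents that add atoms: chloromethyl methyl ether, COCCl
Why: Williamson-type O-alkylation of both phenoxides installs the acetal ethers that later direct metalation and come off under mild acid.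

Step 5
Reactants: 7 1,3-bis(methoxymethoxy)benzene; 5 (E)-8-bromo-2,6-dimethyloct-6-en-2-ol
Product: 9 (E)-8-[2,6-bis(methoxymethoxy)phenyl]-2,6-dimethyloct-6-en-2-ol, via aryllithium 8 (not isolated)
Conditions: 7 (2.3 equiv), n-BuLi (2.2 equiv), THF, 0 → 23 °C; CuBr·SMe2 (1.1 equiv), −40 °C; then 5 (1 equiv), −40 → 0 °C
Reagents that add atoms: none
Why: Directed ortho-metalation occurs at C2 between the two MOM ethers, and the derived aryl cuprate displaces the primary allylic bromide (SN2) with retention of the E alkene, one aryl equivalent serving as base for the free OH.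

Step 6
Reactants: 9 (E)-8-[2,6-bis(methoxymethoxy)phenyl]-2,6-dimethyloct-6-en-2-ol
Product: 11 4-R-3,5-bis(methoxymethoxy)phenol, via arylboronate 10 (not isolated)
Conditions: [Ir(OMe)(cod)]2 (1.5 mol %), dtbpy (3 mol %), B2pin2 (2 equiv), THF, 70 °C; then aq. NaOH, 30% H2O2, 0 °C
Reagents that add atoms: bis(pinacolato)diboron, CC1(C)OB(OC1(C)C)B1OC(C)(C)C(C)(C)O1 (boron held only in 10); hydrogen peroxide, OO
Why: Hartwig–Miyaura iridium-catalysed C–H borylation is sterically controlled and takes the only ring C–H without an ortho substituent (C5), and C–B oxidation then gives the third ring oxygen as the single free OH of a symmetric phenol, the trisubstituted alkene and the transiently O-borylated carbinol being unaffected.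

Step 7
Reactants: 11 4-R-3,5-bis(methoxymethoxy)phenol
Product: 12 2-hydroxy-5-R-4,6-bis(methoxymethoxy)benzaldehyde
Conditions: MgCl2 (2 equiv), Et3N (4 equiv), (CH2O)n (6 equiv), MeCN, 75 °C
Reagents that add atoms: paraformaldehyde (formaldehyde unit), C=O
Why: Casnati–Skattebøl ortho-formylation of the magnesium phenoxide can only give one isomer because the two ortho positions are equivalent and the para position is blocked, a second formaldehyde acting as hydride acceptor.

Step 8
Reactants: 12 2-hydroxy-5-R-4,6-bis(methoxymethoxy)benzaldehyde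
Product: 14 5-R-4,6-bis(methoxymethoxy)-2,3-dihydro-1-benzofuran-3-ol (racemic), via epoxide 13 (not isolated)
Conditions: Me3S(O)I (3 equiv), NaH (4.5 equiv), DMSO–THF, 23 → 50 °C
Reagents that add atoms: trimethylsulfoxonium iodide, C[S+](C)(C)=O.[I-]
Why: Corey–Chaykovsky methylene transfer to the aldehyde gives an aryl epoxide that the ortho phenoxide opens at the CH2 terminus (5-exo-tet) to close the furan ring, the racemic carbinol centre being erased in the next step.

Step 9
Reactants: 14 5-R-4,6-bis(methoxymethoxy)-2,3-dihydro-1-benzofuran-3-ol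
Product: 16 5-[(E)-3,7-dimethyl-7-(trimethylsilyloxy)oct-2-en-1-yl]-4,6-bis(methoxymethoxy)-3-(trimethylsilyloxy)-1-benzofuran, via ketone 15 (not isolated)
Conditions: n-Pr4N[RuO4] (5 mol %), NMO (1.5 equiv), 4 Å molecular sieves, CH2Cl2, 23 °C; then Et3N (6 equiv), TMSOTf (3.5 equiv), 0 °C; non-aqueous work-up
Reagents that add atoms: trimethylsilyl trifluoromethanesulfonate, C[Si](C)(C)OS(=O)(=O)C(F)(F)F
Why: Ley–Griffith oxidation converts only the secondary benzylic alcohol into the benzofuran-3(2H)-one, whose aromatic enol form is trapped in the same flask as the silyl enol ether while the tertiary alcohol is silylated as well.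

Step 10
Reactants: 16 bis-TMS 3-silyloxybenzofuran
Product: 18 5-R-4,6-bis(methoxymethoxy)-1a,6b-dihydro-1H-cyclopropa[b][1]benzofuran-6b-ol (racemic cis-fused), via siloxycyclopropane 17 (not isolated)
Conditions: Et2Zn (1.5 equiv), CH2I2 (3 equiv), CH2Cl2–Et2O, −15 → 0 °C; pyridine; then K2CO3 (cat.), MeOH, 0 °C
Reagents that add atoms: diiodomethane, ICI
Why: In the Furukawa–Simmons–Smith cyclopropanation the electrophilic zinc carbenoid should take the most nucleophilic π bond (the silyl enol ether C2=C3) ahead of the remote trialkyl alkene, the cis ring fusion is the only one possible, and mild methanolysis removes both TMS groups.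

Step 11
Reactants: 19 catechol
Product: 20 1,2-bis(methoxymethoxy)benzene
Conditions: NaH, MOMCl, DMF, 0 → 23 °C
Reagents that add atoms: chloromethyl methyl ether, COCCl
Why: Williamson-type O-alkylation masks the oxidation-prone catechol with the same acid-labile group used on ring A.

Step 12
Reactants: 20 1,2-bis(methoxymethoxy)benzene
Product: 21 4-bromo-1,2-bis(methoxymethoxy)benzene
Conditions: NBS, MeCN, 0 → 23 °C
Reagents that add atoms: N-bromosuccinimide, O=C1CCC(=O)N1Br
Why: Electrophilic aromatic bromination of the 1,2-dialkoxyarene goes para to one alkoxy group and stops at the monobromide under neutral conditions that leave the acetals intact.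

Step 13
Reactants: 18 cyclopropa[b]benzofuran-6b-ol; 21 4-bromo-1,2-bis(methoxymethoxy)benzene
Product: 23 (2S)-2-[3,4-bis(methoxymethoxy)phenyl]-6-R-5,7-bis(methoxymethoxy)-2,3-dihydro-4H-chromen-4-one, via chromanonyl radical 22 (not isolated)
Conditions: 21 (1.5 equiv), NiBr2·dme (10 mol %), t-Bu-BiOX (12 mol %, the antipode that delivers 2S), [Ir(dF(CF3)ppy)2(dtbbpy)]PF6 (2 mol %), K3PO4, DMA, blue LEDs, 10 °C
Reagents that add atoms: none
Why: Proposed new method: proton-coupled oxidation of the cyclopropanol O–H by the excited iridium photocatalyst with phosphate as base gives a cyclopropyloxy radical that undergoes β-scission of the ring-fusion C1a–C6b bond (strain release and formation of the oxygen-stabilised radical 22; scission of the other cyclopropane bond is reversible by 3-exo re-addition to the ketone, so both channels funnel to 22), which is the one-carbon expansion of the furanone to the pyranone; the chiral (BiOX)(aryl)nickel bromide formed by oxidative addition of 21 to zerovalent nickel captures planar 22, reductive elimination from the trivalent nickel species forms the C2–aryl bond and sets C2 (S) under ligand control, and the reduced photocatalyst returns monovalent nickel to zerovalent nickel; the closest known reaction types are the Saegusa–Ito and Dowd–Beckwith radical ring expansions, photoredox/nickel arylation of radicals released by β-scission of cycloalkanols, and enantioselective nickel/photoredox arylation of α-heteroatom radicals with bis(oxazoline) ligands.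

Step 14
Reactants: 23 (2S)-tetra-MOM flavanone
Product: 24 prokinawan
Conditions: HCl (2 M) in MeOH–THF, 30 °C
Reagents that add atoms: none
Why: Acid-catalysed acetal methanolysis cleaves the four aryl MOM ethers as dimethoxymethane under conditions chosen to be too mild to ionise the tertiary alcohol, cyclise the ortho-allyl phenol or open the flavanone ring, so C2 (S) and the E alkene are carried through.

## Compound list

1 | hept-6-yn-2-one | CC(=O)CCCC#C | starting material
2 | 2-methylhept-6-yn-2-ol | CC(C)(O)CCCC#C | intermediate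
3 | [(E)-6-(dimethylalumanyloxy)-2,6-dimethylhept-1-en-1-yl]dimethylalumane | C[Al](C)/C=C(\C)CCCC(C)(C)O[Al](C)C | intermediate (not isolated)
4 | (E)-3,7-dimethyloct-2-ene-1,7-diol | OC/C=C(\C)CCCC(C)(C)O | intermediate
5 | (E)-8-bromo-2,6-dimethyloct-6-en-2-ol | BrC/C=C(\C)CCCC(C)(C)O | intermediate
6 | resorcinol (benzene-1,3-diol) | Oc1cccc(O)c1 | starting material
7 | 1,3-bis(methoxymethoxy)benzene | COCOc1cccc(OCOC)c1 | intermediate
8 | [2,6-bis(methoxymethoxy)phenyl]lithium | [Li]c1c(OCOC)cccc1OCOC | intermediate (not isolated)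
9 | (E)-8-[2,6-bis(methoxymethoxy)phenyl]-2,6-dimethyloct-6-en-2-ol | COCOc1cccc(OCOC)c1C/C=C(\C)CCCC(C)(C)O | intermediate
10 | (E)-8-[2,6-bis(methoxymethoxy)-4-(4,4,5,5-tetramethyl-1,3,2-dioxaborolan-2-yl)phenyl]-2,6-dimethyloct-6-en-2-ol | COCOc1cc(B2OC(C)(C)C(C)(C)O2)cc(OCOC)c1C/C=C(\C)CCCC(C)(C)O | intermediate (not isolated)
11 | 4-[(E)-7-hydroxy-3,7-dimethyloct-2-en-1-yl]-3,5-bis(methoxymethoxy)phenol | COCOc1cc(O)cc(OCOC)c1C/C=C(\C)CCCC(C)(C)O | intermediate
12 | 2-hydroxy-5-[(E)-7-hydroxy-3,7-dimethyloct-2-en-1-yl]-4,6-bis(methoxymethoxy)benzaldehyde | O=Cc1c(O)cc(OCOC)c(C/C=C(\C)CCCC(C)(C)O)c1OCOC | intermediate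
13 | 4-[(E)-7-hydroxy-3,7-dimethyloct-2-en-1-yl]-3,5-bis(methoxymethoxy)-2-(oxiran-2-yl)phenol (racemic; phenoxide in the flask) | Oc1cc(OCOC)c(C/C=C(\C)CCCC(C)(C)O)c(OCOC)c1C1CO1 | intermediate (not isolated)
14 | 5-[(E)-7-hydroxy-3,7-dimethyloct-2-en-1-yl]-4,6-bis(methoxymethoxy)-2,3-dihydro-1-benzofuran-3-ol (racemic) | OC1COc2cc(OCOC)c(C/C=C(\C)CCCC(C)(C)O)c(OCOC)c21 | intermediate
15 | 5-[(E)-7-hydroxy-3,7-dimethyloct-2-en-1-yl]-4,6-bis(methoxymethoxy)-1-benzofuran-3(2H)-one | O=C1COc2cc(OCOC)c(C/C=C(\C)CCCC(C)(C)O)c(OCOC)c21 | intermediate (not isolated)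
16 | 5-[(E)-3,7-dimethyl-7-(trimethylsilyloxy)oct-2-en-1-yl]-4,6-bis(methoxymethoxy)-3-(trimethylsilyloxy)-1-benzofuran | C[Si](C)(C)Oc1coc2cc(OCOC)c(C/C=C(\C)CCCC(C)(C)O[Si](C)(C)C)c(OCOC)c12 | intermediate
17 | 5-[(E)-3,7-dimethyl-7-(trimethylsilyloxy)oct-2-en-1-yl]-4,6-bis(methoxymethoxy)-6b-(trimethylsilyloxy)-1a,6b-dihydro-1H-cyclopropa[b][1]benzofuran (racemic, cis-fused) | C[Si](C)(C)OC12CC1Oc1cc(OCOC)c(C/C=C(\C)CCCC(C)(C)O[Si](C)(C)C)c(OCOC)c12 | intermediate (not isolated)
18 | 5-[(E)-7-hydroxy-3,7-dimethyloct-2-en-1-yl]-4,6-bis(methoxymethoxy)-1a,6b-dihydro-1H-cyclopropa[b][1]benzofuran-6b-ol (racemic, cis-fused) | OC12CC1Oc1cc(OCOC)c(C/C=C(\C)CCCC(C)(C)O)c(OCOC)c12 | intermediate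
19 | catechol (benzene-1,2-diol) | Oc1ccccc1O | starting material
20 | 1,2-bis(methoxymethoxy)benzene | COCOc1ccccc1OCOC | intermediate
21 | 4-bromo-1,2-bis(methoxymethoxy)benzene | COCOc1ccc(Br)cc1OCOC | intermediate
22 | 6-[(E)-7-hydroxy-3,7-dimethyloct-2-en-1-yl]-5,7-bis(methoxymethoxy)-4-oxo-3,4-dihydro-2H-chromen-2-yl radical | O=C1C[CH]Oc2cc(OCOC)c(C/C=C(\C)CCCC(C)(C)O)c(OCOC)c21 | intermediate (not isolated)
23 | (2S)-2-[3,4-bis(methoxymethoxy)phenyl]-6-[(E)-7-hydroxy-3,7-dimethyloct-2-en-1-yl]-5,7-bis(methoxymethoxy)-2,3-dihydro-4H-chromen-4-one | O=C1C[C@@H](c2ccc(OCOC)c(OCOC)c2)Oc2cc(OCOC)c(C/C=C(\C)CCCC(C)(C)O)c(OCOC)c21 | intermediate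
24 | prokinawan, (2S)-2-(3,4-dihydroxyphenyl)-5,7-dihydroxy-6-[(E)-7-hydroxy-3,7-dimethyloct-2-en-1-yl]-2,3-dihydro-4H-chromen-4-one | C/C(=C\Cc1c(O)cc2c(c1O)C(=O)C[C@@H](c1ccc(O)c(O)c1)O2)CCCC(C)(C)O | target

## Step count and risks

Total steps: 14. Longest linear sequence: 11 (steps 1, 2, 3, 5, 6, 7, 8, 9, 10, 13, 14).

**Step 13 (the new reaction).** It may fail through β-hydride loss from the alkylnickel species (giving the chromone), through low enantioselectivity, or through competing oxidation of the electron-rich arenes. The fallback uses known chemistry and keeps the ring expansion. Setting out from 18, FeCl3 in DMF at 0 °C (Saegusa–Ito oxidative ring expansion) gives 2-chloro-6-[(E)-7-hydroxy-3,7-dimethyloct-2-en-1-yl]-5,7-bis(methoxymethoxy)-2,3-dihydro-4H-chromen-4-one F1. NaOAc in MeOH then eliminates HCl to give 6-[(E)-7-hydroxy-3,7-dimethyloct-2-en-1-yl]-5,7-bis(methoxymethoxy)-4H-chromen-4-one F2. In parallel, 21 is converted by n-BuLi at −78 °C into [3,4-bis(methoxymethoxy)phenyl]lithium F3 and, with B(OiPr)3 followed by aqueous NH4Cl, into [3,4-bis(methoxymethoxy)phenyl]boronic acid F4. Asymmetric conjugate addition of F4 to F2 catalysed by Pd(OCOCF3)2 and t-BuPyOX (NH4PF6, H2O, ClCH2CH2Cl, 60 °C; ligand antipode chosen for 2S) comes back to the route at 23.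

**Step 10 (chemoselective cyclopropanation).** The zinc carbenoid may also attack the side-chain alkene, and the furan-type enol ether may be sluggish. The fallback sets out from 14. The Ley–Griffith oxidation of step 9 is worked up to isolate ketone 15, and LiN(SiMe3)2 (2.1 equiv, THF, −78 °C) converts it into the dilithium enolate-alkoxide of 15 F5. SmI2 and CH2I2 (−78 → 0 °C) then deliver the methylene through the enolate oxygen; samarium carbenoids of this kind leave unfunctionalised alkenes untouched. Aqueous work-up gives the free cyclopropanol directly, and the route is rejoined at 18.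

**Step 8 (ylide annulation).** The aldehyde of 12 is deactivated as its phenoxide and flanked by two ortho substituents, so methylene transfer may stall. The fallback sets out from 11. Ethyl vinyl ether and pyridinium p-toluenesulfonate give 1-(1-ethoxyethoxy)-4-[(E)-7-(1-ethoxyethoxy)-3,7-dimethyloct-2-en-1-yl]-3,5-bis(methoxymethoxy)benzene F6. s-BuLi/TMEDA (THF, −78 °C) metalates the only type of ring C–H to give {2-(1-ethoxyethoxy)-5-[(E)-7-(1-ethoxyethoxy)-3,7-dimethyloct-2-en-1-yl]-4,6-bis(methoxymethoxy)phenyl}lithium F7. Acylation with 2-chloro-N-methoxy-N-methylacetamide gives 2-chloro-1-{2-(1-ethoxyethoxy)-5-[(E)-7-(1-ethoxyethoxy)-3,7-dimethyloct-2-en-1-yl]-4,6-bis(methoxymethoxy)phenyl}ethan-1-one F8. Pyridinium p-toluenesulfonate in MeOH removes both ethoxyethyl groups to give 2-chloro-1-{2-hydroxy-5-[(E)-7-hydroxy-3,7-dimethyloct-2-en-1-yl]-4,6-bis(methoxymethoxy)phenyl}ethan-1-one F9, and K2CO3 closes the furanone ring by intramolecular O-alkylation. The route is rejoined at 15, which is silylated to 16 as in the second half of step 9.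

## Further compounds

F1 | step 13 | 2-chloro-6-[(E)-7-hydroxy-3,7-dimethyloct-2-en-1-yl]-5,7-bis(methoxymethoxy)-2,3-dihydro-4H-chromen-4-one | O=C1CC(Cl)Oc2cc(OCOC)c(C/C=C(\C)CCCC(C)(C)O)c(OCOC)c21
F2 | step 13 | 6-[(E)-7-hydroxy-3,7-dimethyloct-2-en-1-yl]-5,7-bis(methoxymethoxy)-4H-chromen-4-one | O=c1ccoc2cc(OCOC)c(C/C=C(\C)CCCC(C)(C)O)c(OCOC)c12
F3 | step 13 | [3,4-bis(methoxymethoxy)phenyl]lithium | [Li]c1ccc(OCOC)c(OCOC)c1
F4 | step 13 | [3,4-bis(methoxymethoxy)phenyl]boronic acid | OB(O)c1ccc(OCOC)c(OCOC)c1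
F5 | step 10 | dilithium enolate-alkoxide of 15 (O3 enolate and side-chain alkoxide) | [Li]Oc1coc2cc(OCOC)c(C/C=C(\C)CCCC(C)(C)O[Li])c(OCOC)c12
F6 | step 8 | 1-(1-ethoxyethoxy)-4-[(E)-7-(1-ethoxyethoxy)-3,7-dimethyloct-2-en-1-yl]-3,5-bis(methoxymethoxy)benzene | CCOC(C)Oc1cc(OCOC)c(C/C=C(\C)CCCC(C)(C)OC(C)OCC)c(OCOC)c1
F7 | step 8 | {2-(1-ethoxyethoxy)-5-[(E)-7-(1-ethoxyethoxy)-3,7-dimethyloct-2-en-1-yl]-4,6-bis(methoxymethoxy)phenyl}lithium | CCOC(C)Oc1cc(OCOC)c(C/C=C(\C)CCCC(C)(C)OC(C)OCC)c(OCOC)c1[Li]
F8 | step 8 | 2-chloro-1-{2-(1-ethoxyethoxy)-5-[(E)-7-(1-ethoxyethoxy)-3,7-dimethyloct-2-en-1-yl]-4,6-bis(methoxymethoxy)phenyl}ethan-1-one | CCOC(C)Oc1cc(OCOC)c(C/C=C(\C)CCCC(C)(C)OC(C)OCC)c(OCOC)c1C(=O)CCl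
F9 | step 8 | 2-chloro-1-{2-hydroxy-5-[(E)-7-hydroxy-3,7-dimethyloct-2-en-1-yl]-4,6-bis(methoxymethoxy)phenyl}ethan-1-one | Oc1cc(OCOC)c(C/C=C(\C)CCCC(C)(C)O)c(OCOC)c1C(=O)CCl
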